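**Strategy.** Everything rests on disconnecting ring A (cyclohexane C6–C7–C8–C9–C10–C11; C10 = CHBr, C11 = CMe2, C6 and C7 = ring fusion) at the C6–C11 bond while the oxepane (ring B) is already in place. The key step, modelled on the presumed biosynthesis, is a bromonium-triggered cation–olefin cyclization. A configurationally defined C10–C11 bromonium ion is opened at C11 by C6 of a ring-B allylsilane (silicon on C4). This closes ring A and fixes C6, C10 and the quaternary C11 in one operation. It exploits the CHBr–CMe2 unit of ring A next to the ring-fusion C6–H. The precursor is a seven-membered allylsilane lactone built from (R)-linalool; the oxirane and the bromomethylene enol ether follow.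

Key step: step 8

Remarks on the chemistry:
- Numbering (farnesane type, used for compounds 10 to 20): C1 = bromomethylene carbon, C2 = enol ether carbon (lactone carbonyl before step 11), C3 (bears the C15 methyl) and C4 = oxirane carbons, C5 = CH2, C6 = ring-fusion CH, C7 = ring-fusion carbon bearing oxygen and the C14 methyl, C8 and C9 = CH2, C10 = CHBr, C11 = CMe2. Ring A = C6–C7–C8–C9–C10–C11; ring B = O–C2–C3–C4–C5–C6–C7.
- Assumption: the oxirane is treated as a functional group placed on the finished bicyclic skeleton (rings A and B).
- Assumption: (R)-linalool of high enantiomeric purity, (R)-but-3-yn-2-ol and the L-fructose-derived enantiomer of the Shi ketone are taken as purchasable.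

Step 1
Reactants: 1 (R)-but-3-yn-2-ol
Product: 2 (R,E)-4-(dimethylphenylsilyl)but-3-en-2-ol
Conditions: PhMe2SiH, PtCl2 (cat.), XPhos, THF, 50 °C
Reagents that add atoms: dimethylphenylsilane, C[SiH](C)c1ccccc1
Why: Platinum-catalysed syn hydrosilylation of the terminal alkyne with a bulky phosphine places silicon on the terminal carbon and should give the E-vinylsilane, the carbinol stereocenter being untouched.

Step 2
Reactants: 2 (R,E)-4-(dimethylphenylsilyl)but-3-en-2-ol
Product: 3 (R,E)-4-(dimethylphenylsilyl)but-3-en-2-yl propanoate
Conditions: (EtCO)2O, Et3N, DMAP (cat.), CH2Cl2, 0 °C to rt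
Reagents that add atoms: propanoic anhydride, CCC(=O)OC(=O)CC
Why: DMAP-catalysed acylation of the secondary alcohol, which does not touch the stereocenter.

Step 3
Reactants: 3 (R,E)-4-(dimethylphenylsilyl)but-3-en-2-yl propanoate
Product: 6 (2R,3S,E)-2-methyl-3-(dimethylphenylsilyl)hex-4-enoic acid, via silyl ketene acetal 4 (not isolated), via trimethylsilyl ester 5 (not isolated)
Conditions: LiN(iPr)2, THF, −78 °C; Me3SiCl, Et3N, −78 °C to rt; dilute aq. HCl work-up
Reagents that add atoms: none
Why: Ireland–Claisen rearrangement through a chair transition state with the carbinol methyl equatorial should transfer the (R)-C–O stereocenter to the (S)-C–Si stereocenter and give the E-propenyl group, while the E-ketene acetal formed in THF is expected to place the α-methyl center R, a center that is erased in step 9.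

Step 4
Reactants: 6 (2R,3S,E)-2-methyl-3-(dimethylphenylsilyl)hex-4-enoic acid; 7 (R)-linalool
Product: 10 (R)-3,7-dimethylocta-1,6-dien-3-yl (2R,3S,E)-2-methyl-3-(dimethylphenylsilyl)hex-4-enoate, via acid chloride 8 (not isolated), via lithium linalyl oxide 9 (not isolated)
Conditions: 6, 1-chloro-N,N,2-trimethylprop-1-en-1-amine, CH2Cl2, 0 °C; 7, n-BuLi, THF, −78 °C; mix, −78 to 0 °C
Reagents that add atoms: none
Why: O-acylation of the lithium tertiary alkoxide by an acid chloride made under neutral conditions (no HCl, hence no protodesilylation or ionization of the tertiary allylic alcohol) should give the hindered ester; epimerization of the α-center through a ketene would be without consequence.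

Step 5
Reactants: 10 (R)-linalyl ester
Product: 11 (R)-5-[(S)-3,3-dimethyloxiran-2-yl]-3-methylpent-1-en-3-yl (2R,3S,E)-2-methyl-3-(dimethylphenylsilyl)hex-4-enoate (the 10S epoxide)
Conditions: L-fructose-derived Shi ketone (30 mol%), KHSO5 (as 2KHSO5·KHSO4·K2SO4), K2CO3, Bu4NHSO4, MeCN/CH2(OMe)2/aq. Na2B4O7 buffer, 0 °C
Reagents that add atoms: potassium peroxymonosulfate, [K+].[O-]S(=O)(=O)OO
Why: Shi epoxidation: the chiral dioxirane should attack the unhindered, most electron-rich trisubstituted alkene in preference to the hindered propenylsilane and the vinyl group, and its spiro transition state (reagent control, enantiomeric ketone series) should deliver oxygen to the face that gives the 10S epoxide.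

Step 6
Reactants: 11 epoxy ester
Product: 12 (3R,4S,7R)-7-{2-[(S)-3,3-dimethyloxiran-2-yl]ethyl}-3,7-dimethyl-4-(dimethylphenylsilyl)-4,7-dihydrooxepin-2(3H)-one
Conditions: second-generation Hoveyda–Grubbs catalyst [RuCl2(H2IMes)(=CH–C6H4-2-OiPr)] (5–10 mol%), 1,4-benzoquinone (10 mol%), toluene (2 mM), 80 °C
Reagents that add atoms: none
Why: Ring-closing metathesis between the vinyl group on C7 and the propenyl group on C4 (propene is lost) should close ring B as the seven-membered lactone with a cis C5=C6 bond; no trisubstituted alkene is left to divert the carbene and the quaternary C7 favours closure.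

Step 7
Reactants: 12 epoxy lactone
Product: 13 (3R,4S,7R)-7-[(R)-3-bromo-4-hydroxy-4-methylpentyl]-3,7-dimethyl-4-(dimethylphenylsilyl)-4,7-dihydrooxepin-2(3H)-one
Conditions: Li2NiBr4, THF, 0 °C to rt; pH 7 buffer work-up
Reagents that add atoms: dilithium tetrabromonickelate, [Li+].[Li+].[Ni+2].[Br-].[Br-].[Br-].[Br-]
Why: SN2 opening of the epoxide by soft bromide at the less substituted C10 with inversion should give the 10R bromide; a regioisomeric bromohydrin would funnel into the same bromonium ion in step 8 once its secondary hydroxyl is activated.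

Step 8
Reactants: 13 bromohydrin lactone
Product: 16 (3S,5aR,7R,9aR)-7-bromo-3,6,6,9a-tetramethyl-5a,6,7,8,9,9a-hexahydro-1-benzoxepin-2(3H)-one (trans-fused rings A and B, C4=C5 alkene; 3S,6R,7R,10R in route numbering), via tertiary triflate 14 (not isolated), via bromonium triflate 15 (not isolated)
Conditions: Tf2O, 2,6-di-tert-butyl-4-methylpyridine, CH2Cl2 (5 mM), −78 to −40 °C
Reagents that add atoms: none
Why: Triflation of the tertiary C11 hydroxyl and ionization assisted by the antiperiplanar C10 bromine generate the C10–C11 bromonium ion 15 without any external electrophilic bromine, after which C6, the γ-carbon of the ring-B allylsilane, attacks C11 and the β-silyl cation at C5 loses the silyl group to leave the C4=C5 alkene. The closest known reaction types are the bromonium-initiated cation–olefin cyclization started from a bromohydrin derivative and the allylsilane-terminated cation–olefin cyclization (anti SE2′). Ring A closes through a six-membered chair transition state, endo with respect to the C10–C11 bromonium unit (attack at the tertiary C11, both carbons in the ring) and exo with respect to the C5=C6 π bond. C10 keeps the R configuration installed in step 7 because the bromonium ion is opened anti and bromine ends equatorial, and C6 is set by attack anti to the pseudo-axial C4–Si bond within a chair that holds the C14 methyl axial and the C7–O and C6–C5 bonds equatorial, which gives the trans ring fusion, while C11 becomes the quaternary gem-dimethyl carbon. The step needs capture by C6 to outrun proton loss, triflate return, bromonium transfer between molecules and acid-induced 1,4-elimination across the allylsilane and the allylic lactone C7–O bond; the intramolecular six-membered geometry, high dilution, low temperature, the non-nucleophilic counter-ion and the hindered base that buffers triflic acid secure this, and the silicon-bearing C4 stereocenter secures the C6 face.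

Step 9
Reactants: 16 β,γ-unsaturated bicyclic lactone
Product: 17 (5aR,7R,9aR)-7-bromo-3,6,6,9a-tetramethyl-5a,6,7,8,9,9a-hexahydro-1-benzoxepin-2(5H)-one (C3=C4 alkene conjugated with the lactone)
Conditions: DBU, CH2Cl2, rt
Reagents that add atoms: none
Why: Base-mediated isomerization through the extended enolate moves the double bond into conjugation as the trisubstituted C3=C4 alkene and erases the C3 center; the equatorial C10 bromide has no antiperiplanar hydrogen for E2 elimination.

Step 10
Reactants: 17 conjugated lactone
Product: 18 (3S,4S,6R,7R,10R)-3,4-epoxy lactone (oxirane on the ring-B face syn to H6)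
Conditions: DMDO, acetone/CH2Cl2, 0 °C to rt
Reagents that add atoms: dimethyldioxirane, CC1(C)OO1
Why: Concerted dioxirane epoxidation of the enoate should occur on the ring-B face syn to H6, opposite to the axial C14 methyl on C7 and the axial methyl on C11, which sets 3S and 4S.

Step 11
Reactants: 18 epoxy lactone
Product: 19 (3S,4S,6R,7R,10R)-2-(dibromomethylidene) ether (C2=CBr2 in place of the lactone C=O)
Conditions: Ph3P+CHBr2 Br−, KOtBu, THF, 0 °C; then 18, 0 to 50 °C
Reagents that add atoms: (dibromomethyl)triphenylphosphonium bromide, BrC(Br)[P+](c1ccccc1)(c1ccccc1)c1ccccc1.[Br-]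
Why: Wittig-type dibromomethylenation of the lactone carbonyl, which is held s-cis in the ring and activated by the α-oxygen, run with a preformed ylide so that no Ph3PBr2 or zinc salt is present to open the oxirane.

Step 12
Reactants: 19 dibromomethylidene compound
Product: 20 target CNP0375295.2, (1E,3S,4S,6R,7R,10R)
Conditions: Bu3SnH, Pd(PPh3)4 (5 mol%), toluene, rt
Reagents that add atoms: none
Why: Palladium-catalysed hydrogenolysis of a 1,1-dibromoalkene: zerovalent palladium should insert into the less hindered C–Br bond, the one syn to the ring oxygen and anti to the quaternary C3, and tin hydride transfer with reductive elimination (retention) leaves the bromine syn to C3, the E isomer.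

**Compound list**

1 | (R)-but-3-yn-2-ol | C[C@@H](O)C#C | starting material
2 | (R,E)-4-(dimethylphenylsilyl)but-3-en-2-ol | C[C@@H](O)/C=C/[Si](C)(C)c1ccccc1 | intermediate
3 | (R,E)-4-(dimethylphenylsilyl)but-3-en-2-yl propanoate | CCC(=O)O[C@H](C)/C=C/[Si](C)(C)c1ccccc1 | intermediate
4 | (E)-trimethylsilyl ketene acetal of 3 (methyl trans to OSiMe3) | C/C=C(/O[Si](C)(C)C)O[C@H](C)/C=C/[Si](C)(C)c1ccccc1 | intermediate
5 | trimethylsilyl (2R,3S,E)-2-methyl-3-(dimethylphenylsilyl)hex-4-enoate | C[Si](C)(C)OC(=O)[C@@H](C)[C@H](/C=C/C)[Si](C)(C)c1ccccc1 | intermediate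
6 | (2R,3S,E)-2-methyl-3-(dimethylphenylsilyl)hex-4-enoic acid | OC(=O)[C@@H](C)[C@H](/C=C/C)[Si](C)(C)c1ccccc1 | intermediate
7 | (R)-linalool, (R)-3,7-dimethylocta-1,6-dien-3-ol | C=C[C@](C)(O)CCC=C(C)C | starting material
8 | acid chloride of 6 (same spatial arrangement) | ClC(=O)[C@@H](C)[C@H](/C=C/C)[Si](C)(C)c1ccccc1 | intermediate
9 | lithium (R)-3,7-dimethylocta-1,6-dien-3-olate | C=C[C@](C)([O-])CCC=C(C)C.[Li+] | intermediate
10 | (R)-3,7-dimethylocta-1,6-dien-3-yl (2R,3S,E)-2-methyl-3-(dimethylphenylsilyl)hex-4-enoate | C=C[C@@](C)(CCC=C(C)C)OC(=O)[C@@H](C)[C@H](/C=C/C)[Si](C)(C)c1ccccc1 | intermediate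
11 | (R)-5-[(S)-3,3-dimethyloxiran-2-yl]-3-methylpent-1-en-3-yl (2R,3S,E)-2-methyl-3-(dimethylphenylsilyl)hex-4-enoate | C=C[C@@](C)(CC[C@@H]1OC1(C)C)OC(=O)[C@@H](C)[C@H](/C=C/C)[Si](C)(C)c2ccccc2 | intermediate
12 | (3R,4S,7R)-7-{2-[(S)-3,3-dimethyloxiran-2-yl]ethyl}-3,7-dimethyl-4-(dimethylphenylsilyl)-4,7-dihydrooxepin-2(3H)-one | C[C@]1(CC[C@@H]2OC2(C)C)OC(=O)[C@@H](C)[C@H](C=C1)[Si](C)(C)c3ccccc3 | intermediate
13 | (3R,4S,7R)-7-[(R)-3-bromo-4-hydroxy-4-methylpentyl]-3,7-dimethyl-4-(dimethylphenylsilyl)-4,7-dihydrooxepin-2(3H)-one | C[C@]1(CC[C@@H](Br)C(C)(C)O)OC(=O)[C@@H](C)[C@H](C=C1)[Si](C)(C)c2ccccc2 | intermediate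
14 | tertiary (C11) triflate of 13 | C[C@]1(CC[C@@H](Br)C(C)(C)OS(=O)(=O)C(F)(F)F)OC(=O)[C@@H](C)[C@H](C=C1)[Si](C)(C)c2ccccc2 | intermediate
15 | C10–C11 bromonium ion of the lactone, triflate salt | C[C@]1(CC[C@H]2[Br+]C2(C)C)OC(=O)[C@@H](C)[C@H](C=C1)[Si](C)(C)c3ccccc3.[O-]S(=O)(=O)C(F)(F)F | intermediate
16 | (3S,5aR,7R,9aR)-7-bromo-3,6,6,9a-tetramethyl-5a,6,7,8,9,9a-hexahydro-1-benzoxepin-2(3H)-one | CC1(C)[C@H](Br)CC[C@@]2(C)OC(=O)[C@@H](C)C=C[C@H]12 | intermediate
17 | (5aR,7R,9aR)-7-bromo-3,6,6,9a-tetramethyl-5a,6,7,8,9,9a-hexahydro-1-benzoxepin-2(5H)-one | CC1(C)[C@H](Br)CC[C@@]2(C)OC(=O)C(C)=CC[C@H]12 | intermediate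
18 | (3S,4S,6R,7R,10R)-3,4-epoxide of 17 (oxirane syn to H6) | CC1(C)[C@H](Br)CC[C@@]2(C)OC(=O)[C@@]3(C)O[C@H]3C[C@H]12 | intermediate
19 | (3S,4S,6R,7R,10R)-2-(dibromomethylidene) analogue of 18 | CC1(C)[C@H](Br)CC[C@@]2(C)OC(=C(Br)Br)[C@@]3(C)O[C@H]3C[C@H]12 | intermediate
20 | CNP0375295.2, (1E,3S,4S,6R,7R,10R): trans-fused 10-bromo ring A, ring B with 3,4-oxirane and (E)-bromomethylidene at C2 | CC1(C)[C@H](Br)CC[C@@]2(C)O/C(=C/Br)[C@@]3(C)O[C@H]3C[C@H]12 | target

**Step count.** Total: 12 steps. Longest linear sequence: 12 steps (1 to 20); 7 enters at step 4.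

**Steps most likely to fail**

Step 8 (key step). After ionization the bromonium ion may lose a proton or collapse with triflate. Any unbuffered acid may ionize the tertiary allylic C7–O bond with 1,4-loss of the silyl group. In either case ring closure is outrun. The fallback sets out from 10 and comes back at 16. Ring-closing metathesis of 10 with the catalyst of step 6, the carbene being loaded at the propenylsilane end, would give the alkene lactone F1, which keeps the 4-methylpent-3-enyl chain. Hg(OTf)2·PhNMe2 (divalent mercury) in MeNO2 at −20 °C, then aqueous NaCl, would give the equatorial C10 organomercury chloride F2. Mercurinium formation is reversible, so the chair transition state with attack of C6 anti to silicon selects the C10 configuration under substrate control. Br2/LiBr in pyridine would then replace mercury by bromine with retention to give 16.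

Step 11. The carbonyl of 18, flanked by the fully substituted oxirane carbon, may react too slowly, so that the ylide decomposes or attacks the oxirane first. The fallback sets out from 18 and comes back at 19. Methylenation with Cp2TiMe2 (toluene, 70 °C) would give the exocyclic enol ether F3. Addition of Br2 at −78 °C followed by DBU (bromination–dehydrobromination of an enol ether) would give the (Z)-bromomethylidene compound F4. A second round of the same two operations would give 19; the geometry of F4 does not matter because 19 carries two bromines.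

Step 12. Oxidative addition may occur at the wrong C–Br bond (poor control of the double-bond geometry), both bromines may be reduced, or zerovalent palladium may open the vinyl oxirane. The fallback sets out from 19 and comes back at 20. Bromine–magnesium exchange with i-PrMgCl·LiCl in THF at −78 °C, at the more accessible bromine syn to the ring oxygen, would give the configurationally stable magnesium carbenoid F5. Protonation with MeOH at −78 °C with retention would give 20, with no palladium present.

**Further compounds**

F1 | step 8 | (3R,4S,7R)-3,7-dimethyl-7-(4-methylpent-3-enyl)-4-(dimethylphenylsilyl)-4,7-dihydrooxepin-2(3H)-one | C[C@]1(CCC=C(C)C)OC(=O)[C@@H](C)[C@H](C=C1)[Si](C)(C)c2ccccc2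
F2 | step 8 | C10 chloromercury analogue of 16 (HgCl equatorial in place of Br) | CC1(C)[C@H]([Hg]Cl)CC[C@@]2(C)OC(=O)[C@@H](C)C=C[C@H]12
F3 | step 11 | 2-methylidene analogue of 18 (exocyclic enol ether) | CC1(C)[C@H](Br)CC[C@@]2(C)OC(=C)[C@@]3(C)O[C@H]3C[C@H]12
F4 | step 11 | (Z)-bromomethylidene isomer of 20 (bromine syn to the ring oxygen) | CC1(C)[C@H](Br)CC[C@@]2(C)O/C(=C\Br)[C@@]3(C)O[C@H]3C[C@H]12
F5 | step 12 | C1 chloromagnesium carbenoid of 19 (MgCl syn to the ring oxygen, bromine syn to C3) | CC1(C)[C@H](Br)CC[C@@]2(C)O/C(=C(/Br)[Mg]Cl)[C@@]3(C)O[C@H]3C[C@H]12
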